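**Retrosynthetic overview**
- Target 15 ⇐ 13: the dihydropyran ring is closed last, by intramolecular addition–elimination of the C2 oxygen onto a vinylogous methyl ester (O1–C8a bond). The carbocycle is bought intact as cyclohexane-1,3-dione.
- 13 ⇐ 12: the C4 carbinol comes from CBS reduction of the side-chain ketone, with the ring carbonyl masked as a vinylogous ester.
- 12 ⇐ 11 ⇐ 8 + 9: the C4–C4a bond comes from Claisen-type C-acylation of the dione, followed by O-methylation.
- 8 ⇐ 5 ⇐ 4 ⇐ 1 + 2: C2 is set by Noyori hydrogenation of a β-keto ester made by crossed Claisen condensation (C2–C3 bond).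

Assumption: the SMILES is read as (2S,4R), i.e. heptadecyl and OH cis on the dihydropyran ring; this corresponds to an anti-1,3-diol in the open-chain precursors.

**Route**

Step 1
Reactants: 1 methyl octadecanoate; 2 tert-butyl acetate
Product: 4 tert-butyl 3-oxoicosanoate, via lithium enolate of tert-butyl acetate 3 (not isolated)
Conditions: LDA (2.5 equiv), 2 (2.5 equiv), THF, −78 °C; add 1, −78 → 0 °C; aq NH4Cl
Reagents that add atoms: none
Why: Crossed Claisen condensation in which the non-self-condensing tert-butyl acetate enolate acylates on the methyl ester and the product is held as its stabilised β-keto ester enolate until work-up.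

Step 2
Reactants: 4 tert-butyl 3-oxoicosanoate
Product: 5 tert-butyl (3S)-3-hydroxyicosanoate
Conditions: H2 (50 atm), RuCl2[(S)-BINAP] (0.2 mol %), MeOH, 50 °C
Reagents that add atoms: none
Why: Noyori asymmetric hydrogenation of the chelating β-keto ester, where (S)-BINAP–Ru gives the (S)-β-hydroxy ester (typically ≥97% ee) and so sets C2 of the target.

Step 3
Reactants: 5 tert-butyl (3S)-3-hydroxyicosanoate
Product: 6 (3S)-3-hydroxyicosanoic acid
Conditions: TFA/CH2Cl2 (1:4), 0 °C → rt; recrystallise
Reagents that add atoms: none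
Why: Acidolysis of the tert-butyl ester (E1 loss of isobutylene) frees the acid without touching the stereocentre, and the crystalline acid allows an ee upgrade.

Step 4
Reactants: 6 (3S)-3-hydroxyicosanoic acid
Product: 8 (3S)-3-[(tert-butyldimethylsilyl)oxy]icosanoic acid, via bis-silylated ester 7 (not isolated)
Conditions: TBSCl (2.5 equiv), imidazole (5 equiv), DMF, rt; then K2CO3, MeOH/THF/H2O, rt; 1 M HCl to pH 4, 0 °C
Reagents that add atoms: tert-butyldimethylsilyl chloride, CC(C)(C)[Si](C)(C)Cl
Why: Silylation of both OH groups followed by selective carbonate hydrolysis of the far more labile silyl ester is the standard protection of a β-hydroxy acid as its TBS ether.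

Step 5
Reactants: 8 (3S)-3-[(tert-butyldimethylsilyl)oxy]icosanoic acid; 9 cyclohexane-1,3-dione
Product: 11 2-[(3S)-3-[(tert-butyldimethylsilyl)oxy]icosanoyl]-3-hydroxycyclohex-2-en-1-one, via enol ester 10 (not isolated)
Conditions: DCC (1.2 equiv), DMAP (1.2 equiv), CH2Cl2, 0 °C → rt, 24 h; 1 M HCl wash
Reagents that add atoms: none
Why: Claisen-type C-acylation of the 1,3-dione, in which Steglich O-acylation gives the enol ester and DMAP then transfers the acyl group to C2 to give the hydrogen-bonded triketone, forming the C4–C4a bond.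

Step 6
Reactants: 11 2-[(3S)-3-[(tert-butyldimethylsilyl)oxy]icosanoyl]-3-hydroxycyclohex-2-en-1-one
Product: 12 2-[(3S)-3-[(tert-butyldimethylsilyl)oxy]icosanoyl]-3-methoxycyclohex-2-en-1-one
Conditions: TMSCHN2 (1.5 equiv), PhMe/MeOH (4:1), 0 °C; filter through Et3N-deactivated silica
Reagents that add atoms: (trimethylsilyl)diazomethane, C[Si](C)(C)C=[N+]=[N-]
Why: Diazoalkane O-methylation of the acidic ring enol gives the vinylogous methyl ester, which fixes the future C8a–O position and leaves the out-of-plane side-chain carbonyl as the only ketone-like C=O.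

Step 7
Reactants: 12 2-[(3S)-3-[(tert-butyldimethylsilyl)oxy]icosanoyl]-3-methoxycyclohex-2-en-1-one
Product: 13 2-[(1R,3S)-3-[(tert-butyldimethylsilyl)oxy]-1-hydroxyicosyl]-3-methoxycyclohex-2-en-1-one
Conditions: (S)-Me-CBS (20 mol %), BH3·SMe2 (0.7 equiv), PhMe, −40 → −20 °C; MeOH quench, pH 7 buffer
Reagents that add atoms: none
Why: Corey–Bakshi–Shibata reduction, in which the (S)-oxazaborolidine–borane complex reduces the twisted ketone (the ring C=O is a deactivated vinylogous ester) with the tetrasubstituted alkenyl group as the large substituent, giving the (R)-carbinol (future C4) under reagent control.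

Step 8
Reactants: 13 2-[(1R,3S)-3-[(tert-butyldimethylsilyl)oxy]-1-hydroxyicosyl]-3-methoxycyclohex-2-en-1-one
Product: 15 (2S,4R)-2-heptadecyl-4-hydroxy-2,3,4,6,7,8-hexahydro-5H-chromen-5-one, via desilylated diol 14 (not isolated)
Conditions: TBAF (1.5 equiv), THF, 0 °C → rt; aq NH4Cl; chromatography on Et3N-deactivated silica
Reagents that add atoms: none
Why: Fluoride desilylation frees the C3' alkoxide, which adds to the β-carbon of the vinylogous ester and expels methoxide (6-membered intramolecular oxa-Michael addition–elimination), closing the pyran without touching either stereocentre so that the anti-diol becomes the 2,4-cis product.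

**Compound list**
1 | methyl octadecanoate (methyl stearate) | CCCCCCCCCCCCCCCCCC(=O)OC | starting material
2 | tert-butyl acetate | CC(=O)OC(C)(C)C | starting material
3 | lithium enolate of tert-butyl acetate | [Li]OC(=C)OC(C)(C)C | intermediate
4 | tert-butyl 3-oxoicosanoate | CCCCCCCCCCCCCCCCCC(=O)CC(=O)OC(C)(C)C | intermediate
5 | tert-butyl (3S)-3-hydroxyicosanoate | CCCCCCCCCCCCCCCCC[C@H](O)CC(=O)OC(C)(C)C | intermediate
6 | (3S)-3-hydroxyicosanoic acid | CCCCCCCCCCCCCCCCC[C@H](O)CC(=O)O | intermediate
7 | tert-butyldimethylsilyl (3S)-3-[(tert-butyldimethylsilyl)oxy]icosanoate | CCCCCCCCCCCCCCCCC[C@H](O[Si](C)(C)C(C)(C)C)CC(=O)O[Si](C)(C)C(C)(C)C | intermediate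
8 | (3S)-3-[(tert-butyldimethylsilyl)oxy]icosanoic acid | CCCCCCCCCCCCCCCCC[C@H](O[Si](C)(C)C(C)(C)C)CC(=O)O | intermediate
9 | cyclohexane-1,3-dione | O=C1CCCC(=O)C1 | starting material
10 | 3-oxocyclohex-1-en-1-yl (3S)-3-[(tert-butyldimethylsilyl)oxy]icosanoate | CCCCCCCCCCCCCCCCC[C@H](O[Si](C)(C)C(C)(C)C)CC(=O)OC1=CC(=O)CCC1 | intermediate
11 | 2-[(3S)-3-[(tert-butyldimethylsilyl)oxy]icosanoyl]-3-hydroxycyclohex-2-en-1-one (triketone, enol form) | CCCCCCCCCCCCCCCCC[C@H](O[Si](C)(C)C(C)(C)C)CC(=O)C1=C(O)CCCC1=O | intermediate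
12 | 2-[(3S)-3-[(tert-butyldimethylsilyl)oxy]icosanoyl]-3-methoxycyclohex-2-en-1-one | CCCCCCCCCCCCCCCCC[C@H](O[Si](C)(C)C(C)(C)C)CC(=O)C1=C(OC)CCCC1=O | intermediate
13 | 2-[(1R,3S)-3-[(tert-butyldimethylsilyl)oxy]-1-hydroxyicosyl]-3-methoxycyclohex-2-en-1-one | CCCCCCCCCCCCCCCCC[C@H](O[Si](C)(C)C(C)(C)C)C[C@@H](O)C1=C(OC)CCCC1=O | intermediate
14 | 2-[(1R,3S)-1,3-dihydroxyicosyl]-3-methoxycyclohex-2-en-1-one | CCCCCCCCCCCCCCCCC[C@H](O)C[C@@H](O)C1=C(OC)CCCC1=O | intermediate
15 | (2S,4R)-2-heptadecyl-4-hydroxy-2,3,4,6,7,8-hexahydro-5H-chromen-5-one | CCCCCCCCCCCCCCCCC[C@H]1C[C@@H](O)C2=C(CCCC2=O)O1 | target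

**Totals**
Total steps: 8. Longest linear sequence: 8 steps (1 → 15).

**Three steps most likely to fail, with fallbacks**

Step 5 (C-acylation): the β-silyloxy acyl group may eliminate or migrate poorly from O to C. The fallback sets out from 8 and 9 and comes back at 12, bypassing the triketone. Acid 8 is reduced with BH3·SMe2 to (3S)-3-[(tert-butyldimethylsilyl)oxy]icosan-1-ol F1 and oxidised with Dess–Martin periodinane to (3S)-3-[(tert-butyldimethylsilyl)oxy]icosanal F2. Dione 9 is converted with MeOH/HC(OMe)3/cat. TsOH into 3-methoxycyclohex-2-en-1-one F3 and iodinated (I2, pyridine, CH2Cl2) to 2-iodo-3-methoxycyclohex-2-en-1-one F4. Nozaki–Hiyama–Kishi coupling of F4 with F2 (CrCl2, cat. NiCl2, DMF) gives 2-[(3S)-3-[(tert-butyldimethylsilyl)oxy]-1-hydroxyicosyl]-3-methoxycyclohex-2-en-1-one F5 as a mixture of C-1' epimers, and Dess–Martin oxidation converges both epimers on ketone 12.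

Step 6 (O-methylation): alkylation could go to the exocyclic enol oxygen, and the product is hydrolytically labile. The fallback sets out from 11 and comes back at 12. Oxalyl chloride with catalytic DMF in CH2Cl2 at 0 °C turns the ring enol into the vinylogous acid chloride 3-chloro-2-[(3S)-3-[(tert-butyldimethylsilyl)oxy]icosanoyl]cyclohex-2-en-1-one F6. Methanol/Et3N at −20 °C then replaces chloride by addition–elimination at the ring carbon only, so the regiochemistry no longer depends on which enol oxygen is alkylated, and the product is 12.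

Step 7 (CBS reduction): this is the least precedented step, since both the chemoselectivity against the ring carbonyl and the facial selectivity on a twisted ketone are argued by analogy. The fallback sets out from 12 and comes back at 15. HF·pyridine in MeCN removes the silyl ether to give 2-[(3S)-3-hydroxyicosanoyl]-3-methoxycyclohex-2-en-1-one F7. Its free hydroxyl adds to the doubly activated ring C-3 and expels methanol (brief PPTS if needed) to give (2S)-2-heptadecyl-2,3,7,8-tetrahydro-4H-chromene-4,5(6H)-dione F8. Luche reduction of F8 (NaBH4, CeCl3·7H2O, MeOH, −78 °C) then sets C4 by substrate control: axial hydride attack on the half-chair with the C17 chain equatorial gives the 2,4-cis alcohol 15. The C4 carbonyl is expected to react before C5 because it is the more ketone-like of the two, but this selectivity is also unproven and any C5-reduced isomer would have to be separated.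

**Further compounds**
F1 | step 5 | (3S)-3-[(tert-butyldimethylsilyl)oxy]icosan-1-ol | CCCCCCCCCCCCCCCCC[C@H](O[Si](C)(C)C(C)(C)C)CCO
F2 | step 5 | (3S)-3-[(tert-butyldimethylsilyl)oxy]icosanal | CCCCCCCCCCCCCCCCC[C@H](O[Si](C)(C)C(C)(C)C)CC=O
F3 | step 5 | 3-methoxycyclohex-2-en-1-one | COC1=CC(=O)CCC1
F4 | step 5 | 2-iodo-3-methoxycyclohex-2-en-1-one | COC1=C(I)C(=O)CCC1
F5 | step 5 | 2-[(3S)-3-[(tert-butyldimethylsilyl)oxy]-1-hydroxyicosyl]-3-methoxycyclohex-2-en-1-one (C-1' epimers) | CCCCCCCCCCCCCCCCC[C@H](O[Si](C)(C)C(C)(C)C)CC(O)C1=C(OC)CCCC1=O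
F6 | step 6 | 3-chloro-2-[(3S)-3-[(tert-butyldimethylsilyl)oxy]icosanoyl]cyclohex-2-en-1-one | CCCCCCCCCCCCCCCCC[C@H](O[Si](C)(C)C(C)(C)C)CC(=O)C1=C(Cl)CCCC1=O
F7 | step 7 | 2-[(3S)-3-hydroxyicosanoyl]-3-methoxycyclohex-2-en-1-one | CCCCCCCCCCCCCCCCC[C@H](O)CC(=O)C1=C(OC)CCCC1=O
F8 | step 7 | (2S)-2-heptadecyl-2,3,7,8-tetrahydro-4H-chromene-4,5(6H)-dione | CCCCCCCCCCCCCCCCC[C@H]1CC(=O)C2=C(CCCC2=O)O1
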